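(The numbers in the tables are calculated from invented constants, noise included.)

I began at the earliest readings of the closed-flask runs, where L and X, charged at once, gave E and Q, and from these I had to judge set-ups that handle the same charge in different ways.

in all of them: L 0.40 M

| charge | X | remark | time |
|---|---|---|---|
| red | 1.2 equiv | run made earlier |  |
| blue | 0.60 equiv | run made earlier |  |
| ochre | 0.90 equiv | run made earlier |  |
| Tuesday's | 1.20 equiv | one stirred flow tank at steady state, fed with the mixture as stated, mean residence time 7.50 d |  |
| Wednesday's | 1.20 equiv | a closed flask charged with all of it at once and left for 2.5 d | 2.5 d |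
| Saturday's | 1.20 equiv | a single well-mixed tank run continuously and read at steady state, 2.5 d in it on average |  |
| Thursday's | 1.20 equiv (fed, over 2.50 d) | all but X at the start; X goes in evenly over 2.50 d, the run ends at 2.5 d | 2.5 d |

red run (percent of the L charged)

| time / d | E / % | Q / % |
|---|---|---|
| 0.625 | 53.9 | 15.4 |
| 1.25 | 67.5 | 15.7 |
| 2.08 | 76.4 | 15.9 |
| 2.50 | 78.8 | 15.2 |

blue run (percent of the L charged)

| time / h | E / % | Q / % |
|---|---|---|
| 10.0 | 23.2 | 4.6 |
| 20.0 | 40.2 | 6.0 |
| 25.0 | 43.0 | 3.1 |
| 40.0 | 48.9 | 5.1 |

ochre run (percent of the L charged)

| time / h | E / % | Q / % |
|---|---|---|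
| 5.00 | 14.1 | 3.8 |
| 12.0 | 37.2 | 7.7 |
| 25.0 | 55.0 | 11.1 |
| 40.0 | 63.9 | 10.2 |

(readings scatter by 1 percentage point)

- the set-up with the highest share of E in all that became E or Q, at the outlet or at the end ("none" if the first two lie within 2 percentage points) (Tuesday's / Wednesday's / Saturday's / Thursday's / none)
- share of E in all that became E or Q, at the outlet or at the end, Tuesday's
- share of E in all that became E or Q, at the outlet or at the end, Wednesday's
- share of E in all that became E or Q, at the outlet or at the end, Saturday's
- share of E in all that became E or Q, at the outlet or at the end, Thursday's

- the stated concentrations are those of everything mixed, before any reaction; amounts are the same in each set-up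
- the analysis behind the earlier runs scatters by 1 percentage point, standard deviation
- the feed brings no volume worth counting
- the earlier runs were made in a closed, stirred flask
- a reading or a percentage of E counts all its forms, free or not

In the red run E gained 25 percentage points after 0.625 d, more than the scatter, while Q read 15.4% at that first reading and 15.2% at the last, so E went on forming after Q had stopped. The last Q reading fell with the charge of X, from 15.2% in red through 10.2% in ochre to 5.1% in blue, so I took Q to need fresh X, which I took a closed flask to use up early. A flat curve can be replaced by its mean, so I took the mean of the red Q readings, 15.5%, and called it the ceiling of Q: the Q that stands in a closed flask of this charge once its early fresh X has passed. Wednesday's is such a flask, so my reckoning of its share of E, the selectivity, was: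

share = E / (E + ceiling) = 78.8% / (78.8% + 15.5%) = 83.5%

Using the last red Q reading in place of the mean moved this by 0.31 points, so the flattening cost little. In Thursday's, though, X goes in until 2.50 d, later than the first red reading, and the tanks of Tuesday's and Saturday's receive X without pause, so I put no number on those three.

The forecast, holding that “Q is one order higher in X than E”, gave 90.5% for Tuesday's, 83.5% for Wednesday's, 87.5% for Saturday's and 93% for Thursday's, and named Thursday's as best. Its figure for Wednesday's rests on the same red run as mine.

The flask gave 46.0% for Tuesday's, 83.4% for Wednesday's, 45.9% for Saturday's and 58.4% for Thursday's, so the best was Wednesday's.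

    L → Z (k = 0.00693 min⁻¹)
    X → G (k = 0.00374 min⁻¹)
    Z + G → E (k = 0.00779 M⁻¹ min⁻¹)
    L + E ⇌ J, settled at all times (K = 0.700 M⁻¹)
    X + E → Q (k = 0.0139 M⁻¹ min⁻¹)

In Wednesday's, at 0.107 d, free E had a half-life of 0.13 d against X, shorter than the run's 2.5 d, yet by the asked time X stood at 0% and E at 77.7%. Thursday's ended with X at 4.68% of its charge and Q at 28.7%, twice the ceiling. The neighbour, Wednesday's read at 15 h, held E at 52.0% and X at 0.92% of its charge, so the ceiling gives 77.0% there, and the computed share was 77.7%.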